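At 3.0 min I had to read the target in beta, theta, epsilon and eta, which share their charges and differ in how and how warm they were run.

| setting | birch | larch | elm | beta | theta | epsilon | eta |
|---|---|---|---|---|---|---|---|
| substrate | 0.015 M | 0.015 M | 0.015 M | 0.015 M | 0.015 M | 0.015 M | 0.015 M (fed, over 2.0 min) |
| reagent | 7.5 mM | 10 mM | 16 mM | 7.50 mM | 7.50 mM (fed, over 2.0 min) | 7.50 mM | 7.50 mM |
| temperature | −25 °C | −14 °C | −25 °C |  | −20 °C | −20 °C |  |
| remark | run made earlier | run made earlier | run made earlier | everything together at the start at −40 °C, warmed to −20 °C at 2.0 min | all else is in the flask from the start; the feed brings no volume worth counting | everything together at the start | the addition at −40 °C, then warmed to −20 °C; the feed brings no volume worth counting |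
| time |  |  |  | 3.0 min | 3.0 min | 3.0 min | 3.0 min |

| run | time / min | target / % | substrate / % |
|---|---|---|---|
| birch | 0.417 | 10.9 | 88.6 |
| birch | 1.00 | 22.8 | 76.8 |
| birch | 2.00 | 35.8 | 63.8 |
| birch | 3.00 | 44.1 | 55.0 |
| larch | 0.250 | 17.0 | 82.7 |
| larch | 0.500 | 30.0 | 69.9 |
| larch | 1.33 | 53.0 | 46.4 |
| larch | 3.00 | 66.4 | 33.9 |
| elm | 0.833 | 28.9 | 71.2 |
| elm | 1.50 | 44.1 | 56.1 |
| elm | 2.50 | 59.1 | 40.9 |
| elm | 3.00 | 64.4 | 35.3 |

(readings scatter by 0.3 percentage points)

* the flask with the highest amount of target, in percent of the substrate charged ("all alike" if they lie within 1.5 percentage points) (beta / theta / epsilon / eta / all alike)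
* final target, as a percentage of the substrate charged, in beta
* final target, as a percentage of the substrate charged, in theta
* final target, as a percentage of the substrate charged, in epsilon
* final target, as a percentage of the substrate charged, in eta



I built the flask up one process at a time, beginning with the main step and leaving time out. In birch at 3.00 min, substrate and target summed to 99.1%, so I took one substrate to give one target, and I assumed one reagent spent on each. A substrate molecule then becomes target only if it finds a reagent of its own. That gave me the ceiling, c(reagent) charged divided by c(substrate) charged, here 50.0% of the substrate, with reagent as the limiting reagent. Larch has a ceiling of 66.7% and read 66.4% at 3.00 min, 0.30 percentage points under it, which fits that assumption.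

Next I added the pace. Up to each run's first reading, the substrate in elm had been falling 1.40 times as fast as in birch, less than the 2.13 times the reagent and close to its square root, 1.46. I therefore took the rate as c(substrate) times the square root of c(reagent). The approach to the ceiling slows as the reagent goes, and birch, with the same ceiling, stood at 88.2% of it at 3.00 min.

Last came temperature and feeding. Epsilon has birch's charges but is warmer, so I put it above 44.1% and under the ceiling. Theta stayed at −20 °C but received its reagent over 2.0 min, and I placed it under epsilon as well. Beta and eta spent less time warm than epsilon, 1.00 min against 3.0 min, so I placed both under epsilon.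

The forecast named epsilon, giving 49.4% there, 44.9% for theta, 36.6% for beta and 33.6% for eta, and said of epsilon “about 49%, reagent nearly exhausted”.

The flasks gave 49.4% in epsilon, 45.0% in theta, 36.6% in beta and 33.7% in eta, so epsilon held the most target.

    substrate + reagent → target, rate k1*[substrate]*[reagent]^0.5 (k = 0.0870 L⁰·⁵ mol⁻⁰·⁵ s⁻¹, Ea = 42.0 kJ mol⁻¹)
    (constants at −20 °C)

Epsilon stood just under its ceiling of 50.0%, with 1.2% of its reagent left at 3.00 min, while eta still had 33% left and reached 50.0% by 30.0 min. I then took the neighbour of eta charged with 0.0045 M of reagent. Its ceiling is 30.0%, which lies below the 33.7% that eta gave, so I expected this flask to end under eta. It gave 24.9%, which is 83.0% of its ceiling, with 17.1% of its reagent left at 3.00 min.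

(The data come from a simulation with made-up constants; the scatter is artificial.)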